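(All runs come from a simulation on assumed constants; the scatter is artificial.)

A leftover opens the case: beta charges 0.0200 M more Xa than Xb, the limiting reagent, yet its last reading, 0.0157 M at 22 min, lies below that leftover. Xa has fallen past the one-to-one count with Xb, and the zeta question lives in that tail.

| flask | Xa | Xb | Xc | time |
|---|---|---|---|---|
| beta | 0.100 M | 0.0800 M | 0.0100 M |  |
| eta | 0.100 M | 0.0800 M | 0.00500 M |  |
| zeta | 0.0600 M | 0.0400 M | 0.0100 M | 22 min |

| run | time / min | [Xa] / M |
|---|---|---|
| beta run | 3.1 | 0.0733 |
| beta run | 6.3 | 0.0540 |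
| beta run | 9.4 | 0.0389 |
| beta run | 13 | 0.0284 |
| beta run | 16 | 0.0216 |
| beta run | 19 | 0.0185 |
| beta run | 22 | 0.0157 |
| eta run | 3.1 | 0.0858 |
| eta run | 6.3 | 0.0723 |
| eta run | 9.4 | 0.0589 |
| eta run | 13 | 0.0464 |
| eta run | 16 | 0.0377 |
| eta run | 19 | 0.0325 |
| eta run | 22 | 0.0279 |

(readings scatter by 5 × 10⁻⁴ M)

1. apparent order in [Xc] of the starting rate, round the charge of the beta run (the rate where two percent of its Xa have turned into Xp)
2. Xa in the zeta run at 22 min, as a share of the Xa charged

- Overall: Xa + Xb -> Xp, with Xc as catalyst.
- Constant volume, constant temperature.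
- Readings of a species count what is bound in complexes too.
- "The second partner" is Xb.
- An order is taken over about fifteen percent of the charge, up and down.

Zeta's charge resembles a state of beta. Once beta has lost 0.0400 M of Xa, one-to-one counting leaves 0.0400 M of Xb, which is zeta's Xb charge. Let s be the time beta takes to come down to zeta's Xa, and k the tail constant. Zeta is asked at the time of beta's last reading, so this reckoning runs:

c(Xa), zeta = c(Xa), beta's last reading × exp(−k·s)

Start with s. Between the first two beta readings Xa falls at 0.0955 min⁻¹, which gives s = 5.20 min. One scatter shifts it by 0.0873 min, a small term.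

One scatter on the last reading shifts the answer by 3.18 %. The same error moves k by 0.005308 min⁻¹, which adds 2.76 %.

Taken as the first-order fall of Xa per minute across beta's last readings, k reads 0.0532 min⁻¹, and eta's same readings give 0.0502 min⁻¹. At beta's k the shift in s moves the answer by 0.464 %, less than the 3.18 % from the last reading, so k and that reading need care. Frozen at beta's value:

c(Xa), zeta = 0.01191 M, a share of 19.8 %

The forecast gives an order of 1.05 and a share of 19 %, slightly below the share reckoned here, and remarks: "Absence of product might make it slightly faster."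

The flask gives 22.2 % and an order of 0.71, by these steps:

    Xc + Xa → Z + Xh (13.86 L mol⁻¹ min⁻¹)
    Z + Xb → Xp + Xc (32.28 L mol⁻¹ min⁻¹)
    Xa + Xb + Xp → 2 Xp (22.80 L² mol⁻² min⁻¹)
    2 Xb ⇌ Xb2, settled at all times (4.810 L mol⁻¹)

Near the start, product forms at 0.0061 M min⁻¹ in beta and 0.0036 M min⁻¹ in eta, which has half the Xc. Zeta's share stands above the reckoned one, and at k that gap reads as 2.09 min, which on this reckoning makes zeta's head start on beta's curve 3.11 min instead of 5.20 min. In eta, the same k carries 0.0377 M at 16 min to 0.02740 M at 22 min, where the reading is 0.0279 M.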